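**Retrosynthetic overview**

1. Garcinoic acid 22 is cut at C2'–C3' (side chain numbered C1'–C13' outward from C2) by a Negishi sp3–sp2 coupling into chroman iodide 9 and the C14 (E,E,E)-iodotrienoate 18, which already holds all three E alkenes and the carboxyl carbon.
2. 9 comes from ester 7, and 7 from the achiral alkenylphenol 6 by the key step: an enantioselective domino oxypalladation/carbonylation/methoxylation that forms the O1–C2 bond, closes the pyran ring, sets the only stereocentre (C2) and appends C2' with its oxygen function in one operation.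
3. Enabling feature: C2 becomes a fully substituted ring carbon (O1, CH3, C3, C1'), so the C1'–Pd species formed on ring closure has no β-hydrogen and waits for CO; the phenol oxygen on C8a and the 1,1-disubstituted alkene are separated by exactly C4 and C3, which makes the closure 6-exo.
4. 6 comes from 2-methylhydroquinone 1 (monosilylation, ortho-iodination, Negishi alkylation with 4); 18 comes from pent-4-yn-1-ol 10 (carboalumination–iodination, oxidation, isopropenyl addition, Johnson–Claisen, reduction, Wittig).
5. Ring order: the benzene ring is bought with 1; the pyran ring (O1–C2–C3–C4–C4a–C8a) is the only ring formed, in step 4.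

Key step: step 4

Assumption: the (S,S)-configured Bn-BOXAX ligand is taken to give the 2S ester 7 (the spatial arrangement of the natural 2R chromanols); if the sense of induction is the reverse, the (R,R) ligand is used with nothing else changed.

**Route**

Step 1
Reactants: 1 2-methylbenzene-1,4-diol (2-methylhydroquinone)
Product: 2 2-methyl-4-[(triisopropylsilyl)oxy]phenol
Conditions: i-Pr3SiCl (1.0 equiv), imidazole, DMF, −20 → 0 °C
Reagents that add atoms: triisopropylsilyl chloride, CC(C)[Si](Cl)(C(C)C)C(C)C
Why: Sterically controlled monosilylation, in which the hydroxyl flanked by two ring hydrogens should react with the bulky chlorosilane faster than the hydroxyl next to the methyl group, leaving free the oxygen that becomes O1.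

Step 2
Reactants: 2 2-methyl-4-[(triisopropylsilyl)oxy]phenol
Product: 3 2-iodo-6-methyl-4-[(triisopropylsilyl)oxy]phenol
Conditions: N-iodosuccinimide (1.05 equiv), CF3CO2H (cat.), MeCN, 0 °C, dark
Reagents that add atoms: N-iodosuccinimide, O=C1CCC(=O)N1I
Why: Electrophilic aromatic iodination directed by the free hydroxyl to its only open ortho position, the two positions next to the bulky silyloxy group being shielded and less activated.

Step 3
Reactants: 3 2-iodo-6-methyl-4-[(triisopropylsilyl)oxy]phenol; 4 4-bromo-2-methylbut-1-ene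
Product: 6 2-methyl-6-(3-methylbut-3-en-1-yl)-4-[(triisopropylsilyl)oxy]phenol, via (3-methylbut-3-en-1-yl)zinc bromide 5 (not isolated)
Conditions: 4, Zn dust (activated with BrCH2CH2Br, Me3SiCl), LiCl, THF, 50 °C; then 3, Pd(OAc)2 (2 mol%), SPhos (4 mol%), THF, 25 °C, slow addition of 5
Reagents that add atoms: none
Why: Negishi sp3–sp2 cross-coupling, in which the primary homoallylic alkylzinc halide should couple with the aryl iodide faster than it is protonated by the phenol and without isomerisation of the 1,1-disubstituted alkene.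

Step 4
Reactants: 6 2-methyl-6-(3-methylbut-3-en-1-yl)-4-[(triisopropylsilyl)oxy]phenol
Product: 7 methyl 2-[(2S)-2,8-dimethyl-6-[(triisopropylsilyl)oxy]-3,4-dihydro-2H-chromen-2-yl]acetate
Conditions: Pd(OCOCF3)2 (5 mol%), (S,S)-Bn-BOXAX [(S)-2,2'-bis((4S)-4-benzyl-4,5-dihydrooxazol-2-yl)-1,1'-binaphthyl] (20 mol%), p-benzoquinone (4 equiv), CO (1 atm), MeOH, rt
Reagents that add atoms: carbon monoxide, [C-]#[O+]; methanol, CO
Why: Enantioselective domino Wacker-type oxypalladation/carbonylation/methoxylation: the ligand-bound divalent palladium binds the 1,1-disubstituted alkene, the phenol oxygen adds to the internal alkene carbon (O1–C2 bond, 6-exo-trig closure of the pyran ring), and the primary C1'–Pd species, whose only β-carbon is the new fully substituted C2, cannot undergo β-hydride elimination, so it inserts CO and is cleaved by methanol to the ester while the zerovalent palladium released is reoxidised by p-benzoquinone. The closest known reaction type is the enantioselective domino Wacker/carbonylation of 2-(3-methylbut-3-enyl)phenols to 2-methylchroman-2-ylacetates with palladium bis(trifluoroacetate) and binaphthyl bis(oxazoline) ligands. The single new stereocentre C2 is set in the oxypalladation under catalyst control, the axially chiral ligand distinguishing the two enantiotopic faces of the alkene. The step needs this face selectivity and chemoselectivity for ring closure over intermolecular alkoxycarbonylation of the alkene; the two-carbon tether makes the oxygen attack intramolecular, and the fourfold ligand excess suppresses a ligand-free background reaction. The silyl ether on the second oxygen keeps the arene from being oxidised to a quinone by the benzoquinone.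

Step 5
Reactants: 7 methyl 2-[(2S)-2,8-dimethyl-6-[(triisopropylsilyl)oxy]-3,4-dihydro-2H-chromen-2-yl]acetate
Product: 8 2-[(2S)-2,8-dimethyl-6-[(triisopropylsilyl)oxy]-3,4-dihydro-2H-chromen-2-yl]ethan-1-ol
Conditions: LiAlH4 (1.1 equiv), Et2O, 0 °C; aq NaOH work-up
Reagents that add atoms: none
Why: Hydride reduction of the ester to the primary alcohol, fast enough at 0 °C to outrun any base-induced retro-oxa-Michael opening, so the quaternary C2 centre is retained.

Step 6
Reactants: 8 2-[(2S)-2,8-dimethyl-6-[(triisopropylsilyl)oxy]-3,4-dihydro-2H-chromen-2-yl]ethan-1-ol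
Product: 9 (2S)-2-(2-iodoethyl)-2,8-dimethyl-6-[(triisopropylsilyl)oxy]-3,4-dihydro-2H-chromene
Conditions: I2, PPh3, imidazole, CH2Cl2, 0 °C → rt
Reagents that add atoms: iodine, II
Why: Appel-type iodination of an unhindered primary alcohol by SN2 displacement of the alkoxyphosphonium ion, which does not involve C2.

Step 7
Reactants: 10 pent-4-yn-1-ol
Product: 12 (4E)-5-iodo-4-methylpent-4-en-1-ol, via alkenylalane 11 (not isolated)
Conditions: AlMe3 (3 equiv), Cp2ZrCl2 (25 mol%), CH2Cl2, 0 °C → rt; then I2, THF, −30 → 0 °C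
Reagents that add atoms: trimethylaluminium, C[Al](C)C; iodine, II
Why: Zirconium-catalysed methylalumination of the terminal alkyne (Negishi carboalumination) adds CH3 and aluminium syn with aluminium at the terminus, and iodinolysis with retention gives the E iodoalkene that fixes the C3'=C4' geometry.

Step 8
Reactants: 12 (4E)-5-iodo-4-methylpent-4-en-1-ol
Product: 13 (4E)-5-iodo-4-methylpent-4-enal
Conditions: TEMPO (10 mol%), PhI(OAc)2 (1.1 equiv), CH2Cl2, rt
Reagents that add atoms: none
Why: Nitroxyl-catalysed alcohol oxidation stops at the aldehyde and leaves the iodoalkene untouched.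

Step 9
Reactants: 13 (4E)-5-iodo-4-methylpent-4-enal
Product: 14 (6E)-7-iodo-2,6-dimethylhepta-1,6-dien-3-ol (racemic)
Conditions: CH2=C(CH3)MgBr (1.2 equiv), THF, −78 → −20 °C; H2O quench
Reagents that add atoms: isopropenylmagnesium bromide, C=C(C)[Mg]Br
Why: Grignard 1,2-addition to the aldehyde at low temperature, where iodine–magnesium exchange at the alkenyl iodide does not compete; the racemic carbinol centre is destroyed in the next step.

Step 10
Reactants: 14 (6E)-7-iodo-2,6-dimethylhepta-1,6-dien-3-ol
Product: 16 ethyl (4E,8E)-9-iodo-4,8-dimethylnona-4,8-dienoate, via allyl ketene acetal 15 (not isolated)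
Conditions: CH3C(OEt)3 (6 equiv), EtCO2H (cat.), 140 °C, EtOH distilled off
Reagents that add atoms: triethyl orthoacetate, CCOC(C)(OCC)OCC
Why: Johnson–Claisen rearrangement through a chair transition state with the carbinol substituent equatorial, which should turn the carbinol carbon into the E-trisubstituted C7'=C8' alkene.

Step 11
Reactants: 16 ethyl (4E,8E)-9-iodo-4,8-dimethylnona-4,8-dienoate
Product: 17 (4E,8E)-9-iodo-4,8-dimethylnona-4,8-dienal
Conditions: i-Bu2AlH (1.05 equiv), CH2Cl2, −78 °C; MeOH, then aq potassium sodium tartrate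
Reagents that add atoms: none
Why: Partial ester reduction with one equivalent of the aluminium hydride at −78 °C, where the tetrahedral aluminium hemiacetal survives until work-up and releases the aldehyde.

Step 12
Reactants: 17 (4E,8E)-9-iodo-4,8-dimethylnona-4,8-dienal
Product: 18 ethyl (2E,6E,10E)-11-iodo-2,6,10-trimethylundeca-2,6,10-trienoate
Conditions: Ph3P=C(CH3)CO2Et (1.3 equiv), CH2Cl2, rt → 40 °C
Reagents that add atoms: ethyl 2-(triphenylphosphoranylidene)propanoate, CCOC(=O)C(C)=P(c1ccccc1)(c1ccccc1)c1ccccc1
Why: Wittig olefination with the α-methyl stabilised ylide, which should give the E 2-methyl-2-enoate (C11'=C12') with the carboxyl carbon C13' in place.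

Step 13
Reactants: 9 (2S)-2-(2-iodoethyl)-2,8-dimethyl-6-[(triisopropylsilyl)oxy]-3,4-dihydro-2H-chromene; 18 ethyl (2E,6E,10E)-11-iodo-2,6,10-trimethylundeca-2,6,10-trienoate
Product: 20 ethyl (2E,6E,10E)-13-[(2R)-2,8-dimethyl-6-[(triisopropylsilyl)oxy]-3,4-dihydro-2H-chromen-2-yl]-2,6,10-trimethyltrideca-2,6,10-trienoate, via chromanylethylzinc iodide 19 (not isolated)
Conditions: 9, Zn dust (activated with BrCH2CH2Br, Me3SiCl), LiCl, THF, 40 °C; then 18, PdCl2(dppf) (5 mol%), THF, rt → 45 °C
Reagents that add atoms: none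
Why: Negishi sp3–sp2 coupling in which zinc insertion gives an ester-tolerant alkylzinc iodide that should couple with the E iodoalkene with retention of alkene geometry, the wide-bite-angle ferrocenyl diphosphine favouring reductive elimination over β-hydride elimination; C2 is untouched and only its descriptor changes to R.

Step 14
Reactants: 20 ethyl (2E,6E,10E)-13-[(2R)-2,8-dimethyl-6-[(triisopropylsilyl)oxy]-3,4-dihydro-2H-chromen-2-yl]-2,6,10-trimethyltrideca-2,6,10-trienoate
Product: 22 garcinoic acid, (2E,6E,10E)-13-[(2R)-6-hydroxy-2,8-dimethyl-3,4-dihydro-2H-chromen-2-yl]-2,6,10-trimethyltrideca-2,6,10-trienoic acid, via garcinoic acid ethyl ester 21 (not isolated)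
Conditions: n-Bu4NF (1.2 equiv), THF, 0 °C; then LiOH (5 equiv), THF/MeOH/H2O (degassed, Ar), 40 °C; 1 M HCl to pH 3
Reagents that add atoms: lithium hydroxide, [Li+].[OH-]
Why: Fluoride desilylation of the aryl silyl ether followed by saponification of the enoate, neither of which touches the trisubstituted alkenes, with oxygen excluded because the chromanol phenoxide is easily oxidised.

**Compound list**

1 | 2-methylbenzene-1,4-diol (2-methylhydroquinone) | Cc1cc(O)ccc1O | starting material
2 | 2-methyl-4-[(triisopropylsilyl)oxy]phenol | Cc1cc(O[Si](C(C)C)(C(C)C)C(C)C)ccc1O | intermediate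
3 | 2-iodo-6-methyl-4-[(triisopropylsilyl)oxy]phenol | Cc1cc(O[Si](C(C)C)(C(C)C)C(C)C)cc(I)c1O | intermediate
4 | 4-bromo-2-methylbut-1-ene | C=C(C)CCBr | starting material
5 | (3-methylbut-3-en-1-yl)zinc bromide | C=C(C)CC[Zn]Br | intermediate
6 | 2-methyl-6-(3-methylbut-3-en-1-yl)-4-[(triisopropylsilyl)oxy]phenol | C=C(C)CCc1cc(O[Si](C(C)C)(C(C)C)C(C)C)cc(C)c1O | intermediate
7 | methyl 2-[(2S)-2,8-dimethyl-6-[(triisopropylsilyl)oxy]-3,4-dihydro-2H-chromen-2-yl]acetate | COC(=O)C[C@]1(C)CCc2cc(O[Si](C(C)C)(C(C)C)C(C)C)cc(C)c2O1 | intermediate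
8 | 2-[(2S)-2,8-dimethyl-6-[(triisopropylsilyl)oxy]-3,4-dihydro-2H-chromen-2-yl]ethan-1-ol | OCC[C@]1(C)CCc2cc(O[Si](C(C)C)(C(C)C)C(C)C)cc(C)c2O1 | intermediate
9 | (2S)-2-(2-iodoethyl)-2,8-dimethyl-6-[(triisopropylsilyl)oxy]-3,4-dihydro-2H-chromene | ICC[C@]1(C)CCc2cc(O[Si](C(C)C)(C(C)C)C(C)C)cc(C)c2O1 | intermediate
10 | pent-4-yn-1-ol | C#CCCCO | starting material
11 | dimethylaluminium alkoxide of (4E)-5-(dimethylalumanyl)-4-methylpent-4-en-1-ol (alkenylalane) | C[Al](C)OCCC/C(C)=C/[Al](C)C | intermediate
12 | (4E)-5-iodo-4-methylpent-4-en-1-ol | OCCC/C(C)=C/I | intermediate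
13 | (4E)-5-iodo-4-methylpent-4-enal | O=CCC/C(C)=C/I | intermediate
14 | (6E)-7-iodo-2,6-dimethylhepta-1,6-dien-3-ol (racemic) | C=C(C)C(O)CC/C(C)=C/I | intermediate
15 | 1-ethoxy-1-{[(6E)-7-iodo-2,6-dimethylhepta-1,6-dien-3-yl]oxy}ethene (allyl ketene acetal) | C=C(OCC)OC(CC/C(C)=C/I)C(C)=C | intermediate
16 | ethyl (4E,8E)-9-iodo-4,8-dimethylnona-4,8-dienoate | CCOC(=O)CC/C(C)=C/CC/C(C)=C/I | intermediate
17 | (4E,8E)-9-iodo-4,8-dimethylnona-4,8-dienal | O=CCC/C(C)=C/CC/C(C)=C/I | intermediate
18 | ethyl (2E,6E,10E)-11-iodo-2,6,10-trimethylundeca-2,6,10-trienoate | CCOC(=O)/C(C)=C/CC/C(C)=C/CC/C(C)=C/I | intermediate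
19 | {2-[(2S)-2,8-dimethyl-6-[(triisopropylsilyl)oxy]-3,4-dihydro-2H-chromen-2-yl]ethyl}zinc iodide | I[Zn]CC[C@]1(C)CCc2cc(O[Si](C(C)C)(C(C)C)C(C)C)cc(C)c2O1 | intermediate
20 | ethyl (2E,6E,10E)-13-[(2R)-2,8-dimethyl-6-[(triisopropylsilyl)oxy]-3,4-dihydro-2H-chromen-2-yl]-2,6,10-trimethyltrideca-2,6,10-trienoate | CCOC(=O)/C(C)=C/CC/C(C)=C/CC/C(C)=C/CC[C@]1(C)CCc2cc(O[Si](C(C)C)(C(C)C)C(C)C)cc(C)c2O1 | intermediate
21 | ethyl (2E,6E,10E)-13-[(2R)-6-hydroxy-2,8-dimethyl-3,4-dihydro-2H-chromen-2-yl]-2,6,10-trimethyltrideca-2,6,10-trienoate (garcinoic acid ethyl ester) | CCOC(=O)/C(C)=C/CC/C(C)=C/CC/C(C)=C/CC[C@]1(C)CCc2cc(O)cc(C)c2O1 | intermediate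
22 | garcinoic acid, (2E,6E,10E)-13-[(2R)-6-hydroxy-2,8-dimethyl-3,4-dihydro-2H-chromen-2-yl]-2,6,10-trimethyltrideca-2,6,10-trienoic acid | C/C(=C\CC/C(C)=C/CC[C@]1(C)CCc2cc(O)cc(C)c2O1)CC/C=C(\C)C(=O)O | target

**Step count and risks**

Total step count: 14. Longest linear sequence: 8 steps (steps 1–6, 13, 14; the side-chain branch, steps 7–12, 13, 14, is equally long).

Steps most likely to fail:

1. Step 4. The divalent palladium may be reduced to metal by carbon monoxide before it engages the alkene, so that turnover stalls, or a ligand-free pathway may erode the face selection of the oxypalladation. The fallback sets out from 3 and comes back at 7, closing the same O1–C2 bond without palladium-bound CO and taking the configuration from a separation. A Heck reaction of 3 with but-3-en-2-ol (Pd(OAc)2, NaHCO3, n-Bu4NCl, DMF, 50 °C) should give 4-[2-hydroxy-3-methyl-5-[(triisopropylsilyl)oxy]phenyl]butan-2-one F1, which is in equilibrium with its cyclic hemiketal. Horner–Wadsworth–Emmons reaction with trimethyl phosphonoacetate and NaH (2.2 equiv, THF, reflux) gives the open enoate methyl 5-[2-hydroxy-3-methyl-5-[(triisopropylsilyl)oxy]phenyl]-3-methylpent-2-enoate F2, whose phenoxide closes in the same flask by oxa-Michael addition to racemic methyl 2-[2,8-dimethyl-6-[(triisopropylsilyl)oxy]-3,4-dihydro-2H-chromen-2-yl]acetate F3. Preparative chromatography on a chiral stationary phase then delivers the 2S enantiomer, which is 7; the unwanted enantiomer can be re-equilibrated with NaOMe through retro-oxa-Michael opening and reclosure and recycled.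

2. Step 13. Zinc insertion into the iodide may stall, or the alkylzinc may be lost by protonation and homocoupling before transmetalation, and slow reductive elimination would let β-hydride elimination compete. The fallback sets out from 9 and comes back at 20, replacing metal insertion and zinc-to-palladium transfer by a B-alkyl Suzuki–Miyaura coupling. Iodine–lithium exchange on 9 (t-BuLi, 2.1 equiv, Et2O, −78 °C) and trapping with 9-methoxy-9-borabicyclo[3.3.1]nonane gives the lithium B-alkyl-B-methoxy borate F4, which is coupled without isolation with 18 (PdCl2(dppf), AsPh3, aq K3PO4, DMF, rt) to give 20. Any loss of the silyl group under the basic conditions is harmless, because it leads to 21.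

3. Step 3. The free ortho hydroxyl may protonate the alkylzinc reagent, and the zinc phenoxide may slow oxidative addition and transmetalation; the step also inherits any regiochemical leak from the iodination. The fallback sets out from 2 and comes back at 6, bypassing steps 2 and 3 by making the benzylic C–C bond through an ortho-quinone methide. Casnati–Skattebøl ortho-formylation of 2 (MgCl2, Et3N, paraformaldehyde, MeCN, reflux) gives 2-hydroxy-3-methyl-5-[(triisopropylsilyl)oxy]benzaldehyde F5, with the position fixed by magnesium chelation. NaBH4 (MeOH, 0 °C) reduces it to 2-(hydroxymethyl)-6-methyl-4-[(triisopropylsilyl)oxy]phenol F6. With 2-methylallylmagnesium chloride (3.5 equiv, THF, reflux) the magnesium salt of F6 eliminates to 2-methyl-6-methylidene-4-[(triisopropylsilyl)oxy]cyclohexa-2,4-dien-1-one F7 (an ortho-quinone methide, not isolated), which takes up the Grignard reagent by 1,4-addition to give 6.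

Further compounds
F1 | step 4 | 4-[2-hydroxy-3-methyl-5-[(triisopropylsilyl)oxy]phenyl]butan-2-one | CC(=O)CCc1cc(O[Si](C(C)C)(C(C)C)C(C)C)cc(C)c1O
F2 | step 4 | methyl 5-[2-hydroxy-3-methyl-5-[(triisopropylsilyl)oxy]phenyl]-3-methylpent-2-enoate (E/Z mixture) | COC(=O)C=C(C)CCc1cc(O[Si](C(C)C)(C(C)C)C(C)C)cc(C)c1O
F3 | step 4 | racemic methyl 2-[2,8-dimethyl-6-[(triisopropylsilyl)oxy]-3,4-dihydro-2H-chromen-2-yl]acetate | COC(=O)CC1(C)CCc2cc(O[Si](C(C)C)(C(C)C)C(C)C)cc(C)c2O1
F4 | step 13 | lithium B-{2-[(2R)-2,8-dimethyl-6-[(triisopropylsilyl)oxy]-3,4-dihydro-2H-chromen-2-yl]ethyl}-B-methoxy-9-borabicyclo[3.3.1]nonan-9-uide | [Li+].CO[B-]1(CC[C@]2(C)CCc3cc(O[Si](C(C)C)(C(C)C)C(C)C)cc(C)c3O2)C2CCCC1CCC2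
F5 | step 3 | 2-hydroxy-3-methyl-5-[(triisopropylsilyl)oxy]benzaldehyde | O=Cc1cc(O[Si](C(C)C)(C(C)C)C(C)C)cc(C)c1O
F6 | step 3 | 2-(hydroxymethyl)-6-methyl-4-[(triisopropylsilyl)oxy]phenol | OCc1cc(O[Si](C(C)C)(C(C)C)C(C)C)cc(C)c1O
F7 | step 3 | 2-methyl-6-methylidene-4-[(triisopropylsilyl)oxy]cyclohexa-2,4-dien-1-one | C=C1C=C(O[Si](C(C)C)(C(C)C)C(C)C)C=C(C)C1=O
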